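**Strategy**

Both rings C are β-aryloxy ketones: O1–C2 and O1''–C2'' lie β to C4=O and C4''=O, and the C3–C3'' bond joins the two α-carbons. Opening both C–O bonds therefore leads back to an achiral (E,E)-2,3-bis(4-benzyloxybenzylidene)-1,4-diaryl-1,4-dione, two 2'-hydroxychalcones linked α-carbon to α-carbon, which is assembled from a succinate-derived fulgide and two aryllithiums. One catalytic, two-directional oxa-Michael closure then forms both C–O bonds, both rings C and all four stereocentres (C2 and C2'' by the catalyst, C3 and C3'' by trans equilibration). The precursor carries one free ortho phenol on each ring A; every other oxygen, O5'' included, is a benzyl ether removed in the last step.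

Key step: step 12

**Remarks on the chemistry**

- Configuration: the target is (2S,3R,2''S,3''R). Both rings C are 2,3-trans and the two halves have the same sense.
- Catalyst: of the pseudo-enantiomeric quinine- and quinidine-derived thioureas, step 12 uses the one that gives the 2S and 2''S face selection; the sense of induction is to be established on a model α-substituted 2'-hydroxychalcone.
- Precursor design: O5'' stays benzylated through the key step. A ketone flanked by two free ortho hydroxyls closes quickly without any catalyst (racemic background), offers a second acidic phenol to the catalyst, and gives a 5''-hydroxyflavanone that reopens easily under base.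
- Regiochemistry of both rings A is fixed by directing effects (ortho-metalation between two oxygens; bromination para to the only strong donor), not by selective mono-alkylation of a polyphenol.
- All (E,E)-diene intermediates are handled in amber glassware, since fulgide-type dienes isomerise and electrocyclise in light.

**Route**

Step 1
Reactants: 1 diethyl succinate; 2 4-(benzyloxy)benzaldehyde (2.2 equiv)
Product: 4 (2E,3E)-2,3-bis[4-(benzyloxy)benzylidene]succinic acid, via mono-arylidene half-ester 3 (not isolated)
Conditions: NaOEt (2.5 equiv), EtOH, reflux; then aq. HCl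
Reagents that add atoms: none
Why: Two Stobbe condensations in one pot (ester enolate aldol addition, lactonisation onto the second carboxyl group, base-induced ring opening to the alkylidene carboxylate) turn both methylene groups of the succinate into arylidene units, each stage being driven by irreversible carboxylate formation and each aryl ending trans to the carboxyl on its own carbon, so the (E,E)-diacid is the expected product.

Step 2
Reactants: 4 (2E,3E)-2,3-bis[4-(benzyloxy)benzylidene]succinic acid
Product: 5 (3E,4E)-3,4-bis[4-(benzyloxy)benzylidene]oxolane-2,5-dione (the fulgide)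
Conditions: AcCl, CH2Cl2, 40 °C, amber glassware
Reagents that add atoms: none
Why: Cyclodehydration of the 1,4-diacid through its mixed acetic anhydride gives the five-membered anhydride under base-free conditions that should leave the benzyl ethers and the (E,E)-geometry untouched.

Step 3
Reactants: 6 3,5-bis(benzyloxy)phenol
Product: 7 1,3-bis(benzyloxy)-5-(methoxymethoxy)benzene
Conditions: MOMCl, iPr2NEt, CH2Cl2, 0 °C → rt
Reagents that add atoms: chloromethyl methyl ether, COCCl
Why: O-alkylation of the single free phenol (MOM protection) installs an acid-labile group that directs the coming lithiation to the carbon between OMOM and OBn and can later be removed without touching benzyl ethers.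

Step 4
Reactants: 7 1,3-bis(benzyloxy)-5-(methoxymethoxy)benzene; 5 the fulgide (1.2 equiv)
Product: 9 (2E,3E)-4-[2,4-bis(benzyloxy)-6-(methoxymethoxy)phenyl]-2,3-bis[4-(benzyloxy)benzylidene]-4-oxobutanoic acid, via aryllithium 8 (not isolated)
Conditions: n-BuLi, THF, 0 °C; then added to 5, THF, −78 °C; aq. HCl
Reagents that add atoms: n-butyllithium, [Li]CCCC (supplies only the lithium of 8; no atom of it remains in 9)
Why: Directed ortho-metalation places lithium on the ring carbon flanked by the MOM ether and a benzyloxy group, and the aryllithium then opens the symmetric cyclic anhydride by nucleophilic acyl substitution, the carboxylate set free and the two ortho substituents of the new aryl ketone guarding it against a second addition when the reagent is added to excess 5 at low temperature.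

Step 5
Reactants: 9 the keto acid
Product: 11 (2E,3E)-4-[2,4-bis(benzyloxy)-6-(methoxymethoxy)phenyl]-2,3-bis[4-(benzyloxy)benzylidene]-N-methoxy-N-methyl-4-oxobutanamide, via acyl imidazolide 10 (not isolated)
Conditions: CDI, CH2Cl2, rt; then MeNHOMe·HCl, rt
Reagents that add atoms: N,O-dimethylhydroxylamine hydrochloride, CNOC.Cl; 1,1'-carbonyldiimidazole, O=C(n1ccnc1)n1ccnc1 (supplies only the imidazolyl group of 10)
Why: Activation of the hindered acid as its acyl imidazolide followed by aminolysis (Weinreb amide synthesis) runs under neutral conditions at room temperature, so the diene geometry, the MOM ether and the aryl ketone should not be affected.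

Step 6
Reactants: 12 3-(benzyloxy)phenol
Product: 13 3-(benzyloxy)phenyl acetate
Conditions: Ac2O, pyridine, CH2Cl2, rt
Reagents that add atoms: acetic anhydride, CC(=O)OC(C)=O
Why: O-acetylation turns the hydroxyl into a weakly donating ester, so that the benzyloxy group is the only strong director in the following bromination.

Step 7
Reactants: 13 3-(benzyloxy)phenyl acetate
Product: 14 5-(benzyloxy)-2-bromophenyl acetate
Conditions: NBS, MeCN, 0 °C → rt
Reagents that add atoms: N-bromosuccinimide, O=C1CCC(=O)N1Br
Why: Electrophilic aromatic bromination occurs para to the strongest donor, the benzyloxy group, which is the position ortho to the acetoxy group, and should therefore give essentially one regioisomer with the 1,2,4-pattern of ring A of unit 1.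

Step 8
Reactants: 14 5-(benzyloxy)-2-bromophenyl acetate
Product: 15 5-(benzyloxy)-2-bromophenol
Conditions: K2CO3 (cat.), MeOH, rt
Reagents that add atoms: none
Why: Base-catalysed transesterification with methanol cleaves the aryl acetate under conditions that leave the aryl bromide and the benzyl ether intact.

Step 9
Reactants: 15 5-(benzyloxy)-2-bromophenol
Product: 16 4-(benzyloxy)-1-bromo-2-(methoxymethoxy)benzene
Conditions: MOMCl, iPr2NEt, CH2Cl2, 0 °C → rt
Reagents that add atoms: chloromethyl methyl ether, COCCl
Why: MOM protection of the phenol ortho to bromine gives an ether that survives bromine–lithium exchange, stabilises the aryllithium by coordination and is cleaved later together with the MOM group of unit 2.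

Step 10
Reactants: 16 4-(benzyloxy)-1-bromo-2-(methoxymethoxy)benzene; 11 the Weinreb amide
Product: 18 (2E,3E)-1-[4-(benzyloxy)-2-(methoxymethoxy)phenyl]-4-[2,4-bis(benzyloxy)-6-(methoxymethoxy)phenyl]-2,3-bis[4-(benzyloxy)benzylidene]butane-1,4-dione, via aryllithium 17 (not isolated)
Conditions: n-BuLi, THF, −78 °C; then 11, THF, −78 °C; aq. NH4Cl
Reagents that add atoms: n-butyllithium, [Li]CCCC (supplies only the lithium of 17; no atom of it remains in 18)
Why: Bromine–lithium exchange followed by addition to the Weinreb amide (Weinreb ketone synthesis) stops at the ketone through the chelated tetrahedral intermediate, while the ketone already present is flanked by two ortho alkoxy groups and twisted, and should be far less reactive than the amide at this temperature.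

Step 11
Reactants: 18 the bis-MOM diketone
Product: 19 (2E,3E)-1-[4-(benzyloxy)-2-hydroxyphenyl]-4-[2,4-bis(benzyloxy)-6-hydroxyphenyl]-2,3-bis[4-(benzyloxy)benzylidene]butane-1,4-dione
Conditions: conc. HCl (cat.), MeOH/THF, rt, amber glassware
Reagents that add atoms: none
Why: Acid-catalysed acetal exchange with methanol removes the two MOM groups, the only acetals present, while benzyl ethers are stable and acid-mediated closure of 2'-hydroxy-6'-alkoxychalcones is slow at room temperature, so both ortho phenols should be unveiled without premature racemic cyclisation.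

Step 12
Reactants: 19 the (E,E)-bis-chalcone with one free ortho phenol on each ring A
Product: 21 (2S,3R)-7-(benzyloxy)-2-[4-(benzyloxy)phenyl]-3-{(2S,3R)-5,7-bis(benzyloxy)-2-[4-(benzyloxy)phenyl]-4-oxochroman-3-yl}chroman-4-one, via mono-closed flavanone–chalcone 20 (not isolated)
Conditions: the appropriate pseudo-enantiomer (9-epi-quinine or 9-epi-quinidine series) of 1-[3,5-bis(trifluoromethyl)phenyl]-3-(6'-methoxycinchonan-9-yl)thiourea (20 mol %), toluene, −25 °C → 0 °C
Reagents that add atoms: none
Why: The tertiary amine of the catalyst acts as a general base towards the ortho phenol of a ring A while the thiourea hydrogen-bonds the adjacent ketone, the aryloxide adds to the β-carbon of its own enone (expected first in the more twisted unit 2, forming O1''–C2'', then in unit 1, forming O1–C2) and each enol is protonated at C3'' or C3. This is the bifunctional amine–thiourea catalysed intramolecular oxa-Michael addition known for 2'-hydroxychalcones, α-substituted ones included, run here at both ends of one molecule. Each ring C closes in the 6-endo-trig mode; attack of a phenol on the enone of the other half would need a seven-membered ring and should not compete. C2'' and C2 are set by the catalyst, which exposes the same enone face in both halves, and C3'' and C3 are set by thermodynamic control, because the α-hydrogen of each new flavanone exchanges under the amine and settles trans to the C2 hydrogen with both substituents equatorial. The step needs two face selections of like sense and exactly one nucleophile per enone; the (E)-geometry fixed in the fulgide, the benzyl group on O5'' and a non-polar solvent at low temperature are meant to secure this, and the α-branch, which twists both enones out of conjugation, should pull the equilibrium towards the closed rings. Since two catalyst-controlled events are combined, a wrong-face closure in one half should lead mainly to the separable (2S,3R,2''R,3''S)-type diastereomer and not to the enantiomer, so the enantiomeric purity of 21 is expected to exceed that of a single closure.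

Step 13
Reactants: 21 the pentabenzyl ether
Product: 22 (2S,3R)-3-[(2S,3R)-5,7-dihydroxy-2-(4-hydroxyphenyl)-4-oxochroman-3-yl]-7-hydroxy-2-(4-hydroxyphenyl)chroman-4-one (target, CNP0138443.1)
Conditions: H2 (1 atm), 10% Pd/C, EtOAc/MeOH, rt
Reagents that add atoms: none
Why: Catalytic hydrogenolysis cleaves the five aryl benzyl ethers under neutral conditions in which C3 and C3'' cannot enolise and the cyclic benzylic C2–O1 and C2''–O1'' bonds react much more slowly than O-benzyl groups, so the four stereocentres should pass unchanged into the target if the reaction is stopped once the ethers are consumed.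

**Compound list**

1 | diethyl succinate | CCOC(=O)CCC(=O)OCC | starting material
2 | 4-(benzyloxy)benzaldehyde | O=Cc1ccc(OCc2ccccc2)cc1 | starting material
3 | (E)-4-[4-(benzyloxy)phenyl]-3-(ethoxycarbonyl)but-3-enoic acid (sodium salt in the flask) | CCOC(=O)/C(=C/c1ccc(OCc2ccccc2)cc1)CC(=O)O | intermediate (not isolated)
4 | (2E,3E)-2,3-bis[4-(benzyloxy)benzylidene]succinic acid | OC(=O)/C(=C/c1ccc(OCc2ccccc2)cc1)C(=C/c1ccc(OCc2ccccc2)cc1)\C(=O)O | intermediate
5 | (3E,4E)-3,4-bis[4-(benzyloxy)benzylidene]oxolane-2,5-dione (fulgide) | O(Cc1ccccc1)c1ccc(cc1)/C=C1/C(=O)OC(=O)/C1=C/c1ccc(OCc2ccccc2)cc1 | intermediate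
6 | 3,5-bis(benzyloxy)phenol | Oc1cc(OCc2ccccc2)cc(OCc2ccccc2)c1 | starting material
7 | 1,3-bis(benzyloxy)-5-(methoxymethoxy)benzene | COCOc1cc(OCc2ccccc2)cc(OCc2ccccc2)c1 | intermediate
8 | [2,4-bis(benzyloxy)-6-(methoxymethoxy)phenyl]lithium | [Li]c1c(OCOC)cc(OCc2ccccc2)cc1OCc1ccccc1 | intermediate (not isolated)
9 | (2E,3E)-4-[2,4-bis(benzyloxy)-6-(methoxymethoxy)phenyl]-2,3-bis[4-(benzyloxy)benzylidene]-4-oxobutanoic acid | OC(=O)/C(=C/c1ccc(OCc2ccccc2)cc1)C(=C/c1ccc(OCc2ccccc2)cc1)\C(=O)c1c(OCOC)cc(OCc2ccccc2)cc1OCc1ccccc1 | intermediate
10 | acyl imidazolide of 9 | O=C(n1ccnc1)/C(=C/c1ccc(OCc2ccccc2)cc1)C(=C/c1ccc(OCc2ccccc2)cc1)\C(=O)c1c(OCOC)cc(OCc2ccccc2)cc1OCc1ccccc1 | intermediate (not isolated)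
11 | (2E,3E)-4-[2,4-bis(benzyloxy)-6-(methoxymethoxy)phenyl]-2,3-bis[4-(benzyloxy)benzylidene]-N-methoxy-N-methyl-4-oxobutanamide | CON(C)C(=O)/C(=C/c1ccc(OCc2ccccc2)cc1)C(=C/c1ccc(OCc2ccccc2)cc1)\C(=O)c1c(OCOC)cc(OCc2ccccc2)cc1OCc1ccccc1 | intermediate
12 | 3-(benzyloxy)phenol | Oc1cccc(OCc2ccccc2)c1 | starting material
13 | 3-(benzyloxy)phenyl acetate | CC(=O)Oc1cccc(OCc2ccccc2)c1 | intermediate
14 | 5-(benzyloxy)-2-bromophenyl acetate | CC(=O)Oc1cc(OCc2ccccc2)ccc1Br | intermediate
15 | 5-(benzyloxy)-2-bromophenol | Oc1cc(OCc2ccccc2)ccc1Br | intermediate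
16 | 4-(benzyloxy)-1-bromo-2-(methoxymethoxy)benzene | COCOc1cc(OCc2ccccc2)ccc1Br | intermediate
17 | [4-(benzyloxy)-2-(methoxymethoxy)phenyl]lithium | [Li]c1ccc(OCc2ccccc2)cc1OCOC | intermediate (not isolated)
18 | (2E,3E)-1-[4-(benzyloxy)-2-(methoxymethoxy)phenyl]-4-[2,4-bis(benzyloxy)-6-(methoxymethoxy)phenyl]-2,3-bis[4-(benzyloxy)benzylidene]butane-1,4-dione | O=C(c1ccc(OCc2ccccc2)cc1OCOC)/C(=C/c1ccc(OCc2ccccc2)cc1)C(=C/c1ccc(OCc2ccccc2)cc1)\C(=O)c1c(OCOC)cc(OCc2ccccc2)cc1OCc1ccccc1 | intermediate
19 | (2E,3E)-1-[4-(benzyloxy)-2-hydroxyphenyl]-4-[2,4-bis(benzyloxy)-6-hydroxyphenyl]-2,3-bis[4-(benzyloxy)benzylidene]butane-1,4-dione | O=C(c1ccc(OCc2ccccc2)cc1O)/C(=C/c1ccc(OCc2ccccc2)cc1)C(=C/c1ccc(OCc2ccccc2)cc1)\C(=O)c1c(O)cc(OCc2ccccc2)cc1OCc1ccccc1 | intermediate (precursor of the key step)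
20 | (2S,3R)-5,7-bis(benzyloxy)-2-[4-(benzyloxy)phenyl]-3-{(E)-3-[4-(benzyloxy)-2-hydroxyphenyl]-1-[4-(benzyloxy)phenyl]-3-oxoprop-1-en-2-yl}chroman-4-one | O=C(c1ccc(OCc2ccccc2)cc1O)/C(=C/c1ccc(OCc2ccccc2)cc1)[C@H]1C(=O)c2c(OCc3ccccc3)cc(OCc3ccccc3)cc2O[C@@H]1c1ccc(OCc2ccccc2)cc1 | intermediate (not isolated)
21 | (2S,3R)-7-(benzyloxy)-2-[4-(benzyloxy)phenyl]-3-{(2S,3R)-5,7-bis(benzyloxy)-2-[4-(benzyloxy)phenyl]-4-oxochroman-3-yl}chroman-4-one | O=C1c2ccc(OCc3ccccc3)cc2O[C@H](c2ccc(OCc3ccccc3)cc2)[C@H]1[C@H]1C(=O)c2c(OCc3ccccc3)cc(OCc3ccccc3)cc2O[C@@H]1c1ccc(OCc2ccccc2)cc1 | intermediate (product of the key step)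
22 | (2S,3R)-3-[(2S,3R)-5,7-dihydroxy-2-(4-hydroxyphenyl)-4-oxochroman-3-yl]-7-hydroxy-2-(4-hydroxyphenyl)chroman-4-one | O=C1c2ccc(O)cc2O[C@H](c2ccc(O)cc2)[C@H]1[C@H]1C(=O)c2c(O)cc(O)cc2O[C@@H]1c1ccc(O)cc1 | target

**Step count**

Total: 13 steps. Longest linear sequence: 8 steps (steps 1, 2, 4, 5, 10, 11, 12, 13; the branch through steps 6–9 is equally long).

**Steps most likely to fail, with fallbacks**

The key closure, step 12, is the main risk. The twisted, only singly activated enones may react slowly, face selection may be weak in one or both halves, the closed rings may reopen and reclose under the amine with loss of enantiopurity, or the intermediate dienol may be protonated at the remote carbon and move the double bond. The fallback gives up catalyst control. Starting from 19, closure under thermodynamic conditions with an achiral base (NaOAc, EtOH, reflux) should give the stereo-undefined pentabenzyl biflavanone F1 as a mixture of 2,3-trans,2'',3''-trans isomers. The pair with like sense in both halves is separated from the unlike diastereomer on silica and then resolved by preparative chromatography on a chiral stationary phase. The route is rejoined at 21.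

The second risk is step 10. The aryllithium may lose chemoselectivity and attack the existing ketone or add in conjugate fashion to one of the benzylidene carbons instead of the amide. The fallback replaces the polar addition by a neutral cross-coupling. Starting from keto acid 9, its imidazolide 10 is treated with ethanethiol to give the S-ethyl thioester F2. Aryllithium 17 is transmetalated with ZnBr2 to [4-(benzyloxy)-2-(methoxymethoxy)phenyl]zinc bromide F3. The two are joined with catalytic PdCl2(PPh3)2 in THF (Fukuyama coupling), which tolerates ketones and enones. The route is rejoined at 18.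

The third risk is step 4. A second aryllithium may add to the opened keto-carboxylate or to its cyclic lactol form, giving diaryl carbinol and lactone by-products. The fallback changes the electrophile. Starting from fulgide 5, ring opening with N,O-dimethylhydroxylamine gives the mono-Weinreb amide acid F4. Its carboxylate is formed with LiN(SiMe3)2 and aryllithium 8 is added at −78 °C; the chelated tetrahedral intermediate cannot take a second equivalent. Acidic work-up rejoins the route at 9.

**Further compounds**

F1 | step 12 | 7-(benzyloxy)-2-[4-(benzyloxy)phenyl]-3-{5,7-bis(benzyloxy)-2-[4-(benzyloxy)phenyl]-4-oxochroman-3-yl}chroman-4-one, mixture of 2,3-trans,2'',3''-trans stereoisomers (configuration undefined) | O=C1c2ccc(OCc3ccccc3)cc2OC(c2ccc(OCc3ccccc3)cc2)C1C1C(=O)c2c(OCc3ccccc3)cc(OCc3ccccc3)cc2OC1c1ccc(OCc2ccccc2)cc1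
F2 | step 10 | S-ethyl (2E,3E)-4-[2,4-bis(benzyloxy)-6-(methoxymethoxy)phenyl]-2,3-bis[4-(benzyloxy)benzylidene]-4-oxobutanethioate | CCSC(=O)/C(=C/c1ccc(OCc2ccccc2)cc1)C(=C/c1ccc(OCc2ccccc2)cc1)\C(=O)c1c(OCOC)cc(OCc2ccccc2)cc1OCc1ccccc1
F3 | step 10 | [4-(benzyloxy)-2-(methoxymethoxy)phenyl]zinc bromide | Br[Zn]c1ccc(OCc2ccccc2)cc1OCOC
F4 | step 4 | (2E,3E)-2,3-bis[4-(benzyloxy)benzylidene]-4-[methoxy(methyl)amino]-4-oxobutanoic acid | CON(C)C(=O)/C(=C/c1ccc(OCc2ccccc2)cc1)C(=C/c1ccc(OCc2ccccc2)cc1)\C(=O)O
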